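Atom labels C1–C15 follow germacrane/elemane numbering and are used for the open-chain intermediates as well. The compound numbers are those of the steps and the compound list.

## Analysis of the target

The target 24 is an elemanolide: a cyclohexane (C5–C10) trans-fused at C7/C8 to an α-methylene-γ-butyrolactone (C8–O–C12–C11–C7, methylene C13). All six ring carbons are stereogenic, and a seventh centre lies in the oxirane (C1). In the chair that keeps the lactone diequatorial, the acrolein arm at C5 (C4, methylene C3, formyl C15) and the oxiranyl group at C10 are equatorial and trans to each other. The C6 hydroxyl, the C9 isobutyrate and the C10 methyl (C14) are axial; the hydroxyl is cis to C11 and syn-axial to C14. Three electrophiles (methylene lactone, enal, terminal epoxide) and a base-labile ester sit on one small ring, so strong bases, nucleophiles and acids are excluded late in the route. The hardest bond is C5–C10, which joins a quaternary carbon to a tertiary one, each carrying an unsaturated arm. Read backwards, the oxirane is a vinyl group and the acrolein an isopropenyl group, so C10 and C5 form a trans-1,2-dialkenylcyclohexane. That pair is the retron of a Cope rearrangement of a cyclodeca-1,5-diene, and the strategy rests on it.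

## Retrosynthetic reasoning

**Epoxide (24 from 22 via 23).** The oxirane is the most fragile group and is installed last. In enal 22 the C1=C2 vinyl group is the only alkene that is not conjugated to a carbonyl, so an electrophilic oxygen-transfer reagent should pick it. The vinyl group sits on a quaternary carbon, so no face preference is relied on: the epimeric mixture 23 is resolved by hydrolytic kinetic resolution, which leaves 24.

**Enal (22 from 20).** The C15 formyl group is traced back to the isopropenyl methyl of 20 by allylic oxidation. This must precede the epoxidation, because the isopropenyl alkene of 20 is more electron-rich than the vinyl group and would be epoxidised first.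

**C5–C10 (20 from 19).** Cutting C5–C10 and rejoining C2–C3 turns the cyclohexane into the (1(10)E,4E)-germacradienolide 19. This is the only disconnection that removes the quaternary centre, its tertiary neighbour and both alkenyl arms at once. The forward Cope rearrangement has to go through the chair and has to lie on the elemane side.

**C6 configuration (19 from 17 via 18).** In 19 the C6 hydroxyl is cis to C11. A chromium-mediated ring closure should deliver the other epimer, 17, so C6 is passed through ketone 18 and rebuilt by hydride addition. This makes the route independent of the C6 outcome of the ring closure.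

**C6–C7 and the ten-membered ring (17 from 16).** Cutting C6–C7 opens the macrocycle to bromo-enal 16. The forward allylation forms the ring, the exocyclic C11=C13 alkene and the lactone fusion in one step. It is chosen over a closure at an alkene because both E alkenes are then fixed in the acyclic chain by the geranyl skeleton.

**Functional group adjustments (16 from 12 via 13, 14, 15).** The allylic bromide at C13 and the aldehyde at C6 are unveiled from two silyl ethers of different lability. A methyl group at C13 could not be brominated selectively beside the allylic C–H bonds of two trisubstituted alkenes, so C13 enters already oxygenated. An ester at C6 could not be removed later beside the C9 isobutyrate, so C6 is a silyl ether.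

**C8–C9 (12 from 10, and 10 from 4 and 9).** The C8–C9 bond and both of its stereocentres come from a catalytic asymmetric vinylogous aldol reaction of silyloxyfuran 9 with enal 4. The anti adduct 10 has the relative configuration that 24 needs, and acylation with isobutyryl chloride 11 gives 12.

**Building blocks (4 from 1; 9 from 5 via 7 and 8).** Enal 4 is geraniol 1 after silylation and oxidation of its terminal (E)-methyl group (via 2). Furan 9 comes from butynediol 5 by hydroalumination–iodination to 7, carbonylative lactonisation to 8 and double silylation.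

## Alternatives that were turned down

**Alternative 1:** the lactone bond C7–C11 is cut on a finished cyclohexane. In the forward step a dirhodium carboxamidate decomposes the O8 diazoacetate A2, and the carbene inserts into the equatorial C7–H bond to give the trans lactone A1.
- For: insertion goes with retention, so the lactone fusion follows directly from the ring. On this point it is stronger than the chosen route, which sets C7 in a macrocyclisation.
- Against: the insertion builds none of C5, C6, C8, C9 or the quaternary C10. A2 must already carry all of them, so the hard C5–C10 problem is only moved. The C9–H bond is also a 1,5-site, and the isopropenyl alkene can be cyclopropanated.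
- After A1: α-methylenation under base beside the isobutyrate, acetonide-to-epoxide conversion, desilylation and enal formation still remain.
- Comparison: the chosen strategy offers instead one step that makes the ring, the quaternary centre and both alkenyl arms from a precursor, 19, with only four stereocentres.

**Alternative 2:** C7–C8 is cut. In the forward step cathodic reduction of the open-chain aldehyde–enoate A4 couples the enoate β-carbon with the aldehyde carbon and closes the ring as the trans γ-hydroxy ester A3.
- For: the conditions are mild and need no stoichiometric metal, and the γ-hydroxy ester is set up to lactonise. It is stronger than a 190 °C thermolysis on mildness.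
- Against: A4 must hold C5, C6, C9 and the quaternary C10 as an acyclic array, which means a long linear stereocontrolled sequence. The cis/trans outcome of a six-ring electroreductive closure depends on the chain conformer. The C6 silyloxy group next to the reduced enoate can be expelled, and the α-alkoxy aldehyde can epimerise.
- After A3: methylenation and a protecting-group exchange at C9 are still needed.
- Comparison: the chosen route gives up mildness but needs far fewer stereocentres before its key step, and it sets C5 and C10 there.

**Alternative 3:** C6–C7 is cut. In the forward step a triazolium-derived carbene turns the C6 aldehyde of A6 into an acyl-anion equivalent that adds to C7 of the enoate and gives cyclohexanone A5.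
- For: a chiral catalyst controls the ring-forming step. That is stronger than the conformational control on which the Cope step depends.
- Against: A5 has C5 as a methylene group and C6 as a ketone. The acrolein arm would have to be attached later at a neopentyl position beside C10, with stereocontrol, and the ketone reduced to the axial alcohol. A5 is also a β-silyloxy ketone with an epimerisable C7, so it is prone to elimination under the basic carbene conditions. Aliphatic aldehydes with β-alkyl enoates are slow substrates for this reaction.
- Comparison: the chosen route places the C5 arm and the C10 centre in the same step, and no carbonyl remains beside C7 afterwards.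

Key step: step 14

Remark: the (R,R)-bisphosphoramide of step 6 is assumed to direct the furan to the Re face of the conjugated aldehyde, and the (R,R)-cobalt–salen complex of step 17 to hydrolyse the (1S)-oxirane, as these catalysts do with conjugated aldehydes and with alkyl oxiranes. If a model shows the opposite sense, the mirror-image catalyst is used.

## Route

Step 1
Reactants: 1 geraniol
Product: 2 tert-butyl{[(2E)-3,7-dimethylocta-2,6-dien-1-yl]oxy}dimethylsilane
Conditions: TBSCl, imidazole, CH2Cl2, 0 °C to rt
Reagents that add atoms: tert-butyldimethylsilyl chloride, CC(C)(C)[Si](C)(C)Cl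
Why: Standard silylation of a primary allylic alcohol; a silyl ether at C6 can later be removed beside the C9 isobutyrate without base.

Step 2
Reactants: 2 tert-butyl{[(2E)-3,7-dimethylocta-2,6-dien-1-yl]oxy}dimethylsilane
Product: 4 (2E,6E)-8-[(tert-butyldimethylsilyl)oxy]-2,6-dimethylocta-2,6-dienal, via allylic alcohol 3 (not isolated)
Conditions: SeO2 (cat.), t-BuOOH, salicylic acid (cat.), CH2Cl2, rt; crude, then MnO2, CH2Cl2, rt
Reagents that add atoms: selenium dioxide, O=[Se]=O; tert-butyl hydroperoxide, CC(C)(C)OO
Why: Allylic oxidation (ene reaction, then [2,3]-shift) should attack the distal, more electron-rich alkene at its (E)-methyl group, the other alkene being deactivated by the allylic oxygen; MnO2 then takes alcohol 3 and any aldehyde already formed to the (E)-enal.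

Step 3
Reactants: 5 but-2-yne-1,4-diol
Product: 7 (Z)-2-iodobut-2-ene-1,4-diol, via cyclic alkenylalanate 6 (not isolated)
Conditions: LiAlH4, THF, 0 °C to reflux; then I2, THF, −78 to 0 °C
Reagents that add atoms: iodine, II
Why: Alkoxide-directed anti hydroalumination of the propargylic diol gives the cyclic alkenylalanate, and iodinolysis with retention places iodine cis to the distal hydroxymethyl group.

Step 4
Reactants: 7 (Z)-2-iodobut-2-ene-1,4-diol
Product: 8 3-(hydroxymethyl)furan-2(5H)-one
Conditions: PdCl2(PPh3)2 (cat.), CO (1 atm), K2CO3, THF, 40 °C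
Reagents that add atoms: carbon monoxide, [C-]#[O+]
Why: Palladium-catalysed carbonylative lactonisation of a (Z)-3-iodoallylic alcohol: the acylpalladium species is trapped by the cis hydroxymethyl group to the five-membered butenolide, which is far easier than closure of the geminal hydroxymethyl group to a four-membered ring.

Step 5
Reactants: 8 3-(hydroxymethyl)furan-2(5H)-one
Product: 9 triethyl({2-[(triethylsilyl)oxy]furan-3-yl}methoxy)silane
Conditions: TESOTf (2.3 equiv), Et3N, CH2Cl2, 0 °C
Reagents that add atoms: triethylsilyl trifluoromethanesulfonate, CC[Si](CC)(CC)OS(=O)(=O)C(F)(F)F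
Why: One reagent silylates the primary alcohol and turns the butenolide into the aromatic 2-silyloxyfuran by soft enolisation; C13 thus enters the route at the alcohol oxidation level.

Step 6
Reactants: 4 (2E,6E)-8-[(tert-butyldimethylsilyl)oxy]-2,6-dimethylocta-2,6-dienal; 9 triethyl({2-[(triethylsilyl)oxy]furan-3-yl}methoxy)silane
Product: 10 (5R)-5-[(1S,2E,6E)-8-[(tert-butyldimethylsilyl)oxy]-1-hydroxy-2,6-dimethylocta-2,6-dien-1-yl]-3-{[(triethylsilyl)oxy]methyl}furan-2(5H)-one
Conditions: SiCl4, (R,R)-binaphthyl-2,2'-diamine-derived bisphosphoramide (5 mol %), i-Pr2NEt (cat.), CH2Cl2, −78 °C; aq. NaHCO3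
Reagents that add atoms: none
Why: Catalytic asymmetric vinylogous Mukaiyama aldol reaction, a type that works best with conjugated aldehydes; the furan reacts at C5 (C8), the phosphoramide-bound silicon cation should expose the Re face of the enal (9S) and the open transition state should give the anti adduct (8R).

Step 7
Reactants: 10 (5R)-5-[(1S,2E,6E)-8-[(tert-butyldimethylsilyl)oxy]-1-hydroxy-2,6-dimethylocta-2,6-dien-1-yl]-3-{[(triethylsilyl)oxy]methyl}furan-2(5H)-one; 11 isobutyryl chloride
Product: 12 (1S,2E,6E)-8-[(tert-butyldimethylsilyl)oxy]-2,6-dimethyl-1-[(2R)-5-oxo-4-{[(triethylsilyl)oxy]methyl}-2,5-dihydrofuran-2-yl]octa-2,6-dien-1-yl 2-methylpropanoate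
Conditions: pyridine, DMAP (cat.), CH2Cl2, 0 °C
Reagents that add atoms: none
Why: Acylation of the only free hydroxyl; pyridine is too weak a base to trigger elimination of the new ester across C8–C9, which amine bases stronger than pyridine would cause.

Step 8
Reactants: 12 (1S,2E,6E)-8-[(tert-butyldimethylsilyl)oxy]-2,6-dimethyl-1-[(2R)-5-oxo-4-{[(triethylsilyl)oxy]methyl}-2,5-dihydrofuran-2-yl]octa-2,6-dien-1-yl 2-methylpropanoate
Product: 13 (1S,2E,6E)-8-[(tert-butyldimethylsilyl)oxy]-1-[(2R)-4-(hydroxymethyl)-5-oxo-2,5-dihydrofuran-2-yl]-2,6-dimethylocta-2,6-dien-1-yl 2-methylpropanoate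
Conditions: PPTS (cat.), MeOH/CH2Cl2, 0 °C
Reagents that add atoms: none
Why: Mild acidic methanolysis should cleave the primary triethylsilyl ether well before the tert-butyldimethylsilyl ether, and it touches neither ester nor butenolide.

Step 9
Reactants: 13 (1S,2E,6E)-8-[(tert-butyldimethylsilyl)oxy]-1-[(2R)-4-(hydroxymethyl)-5-oxo-2,5-dihydrofuran-2-yl]-2,6-dimethylocta-2,6-dien-1-yl 2-methylpropanoate
Product: 14 (1S,2E,6E)-1-[(2R)-4-(bromomethyl)-5-oxo-2,5-dihydrofuran-2-yl]-8-[(tert-butyldimethylsilyl)oxy]-2,6-dimethylocta-2,6-dien-1-yl 2-methylpropanoate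
Conditions: CBr4, PPh3, CH2Cl2, 0 °C
Reagents that add atoms: tetrabromomethane, BrC(Br)(Br)Br
Why: Appel bromination of a primary allylic alcohol under neutral conditions; no aldehyde is present yet, so dibromo-olefination cannot interfere.

Step 10
Reactants: 14 (1S,2E,6E)-1-[(2R)-4-(bromomethyl)-5-oxo-2,5-dihydrofuran-2-yl]-8-[(tert-butyldimethylsilyl)oxy]-2,6-dimethylocta-2,6-dien-1-yl 2-methylpropanoate
Product: 15 (1S,2E,6E)-1-[(2R)-4-(bromomethyl)-5-oxo-2,5-dihydrofuran-2-yl]-8-hydroxy-2,6-dimethylocta-2,6-dien-1-yl 2-methylpropanoate
Conditions: aq. HF, MeCN, 0 °C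
Reagents that add atoms: none
Why: Acidic fluoride removes the primary silyl ether without a nucleophilic base, which would quaternise or eliminate at the allylic bromide.

Step 11
Reactants: 15 (1S,2E,6E)-1-[(2R)-4-(bromomethyl)-5-oxo-2,5-dihydrofuran-2-yl]-8-hydroxy-2,6-dimethylocta-2,6-dien-1-yl 2-methylpropanoate
Product: 16 (1S,2E,6E)-1-[(2R)-4-(bromomethyl)-5-oxo-2,5-dihydrofuran-2-yl]-2,6-dimethyl-8-oxoocta-2,6-dien-1-yl 2-methylpropanoate
Conditions: MnO2, CH2Cl2, rt
Reagents that add atoms: none
Why: Heterogeneous oxidation of the only allylic alcohol to the (E)-enal; neutral, and inert to the bromide and the esters.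

Step 12
Reactants: 16 (1S,2E,6E)-1-[(2R)-4-(bromomethyl)-5-oxo-2,5-dihydrofuran-2-yl]-2,6-dimethyl-8-oxoocta-2,6-dien-1-yl 2-methylpropanoate
Product: 17 (1(10)E,4E,6R,7S,8R,9S)-6-hydroxy-9-(isobutyryloxy)germacra-1(10),4,11(13)-trien-12,8-olide
Conditions: CrCl2 (8 equiv), THF, rt, slow addition (final 2 mM)
Reagents that add atoms: none
Why: Intramolecular Nozaki–Hiyama allylation: CrCl2 turns the allylic bromide into an allylchromium species that adds through C7 to the C6 aldehyde, closing the ten-membered ring and creating the exocyclic C11=C13 alkene. Attack on the butenolide face away from the C9 branch should give the trans lactone (7S), and the closed chair transition state with the enal chain equatorial should give H6 anti to H7 (6R). C6 is reset in step 13, so either C6 epimer can be carried on.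

Step 13
Reactants: 17 (1(10)E,4E,6R,7S,8R,9S)-6-hydroxy-9-(isobutyryloxy)germacra-1(10),4,11(13)-trien-12,8-olide
Product: 19 (1(10)E,4E,6S,7S,8R,9S)-6-hydroxy-9-(isobutyryloxy)germacra-1(10),4,11(13)-trien-12,8-olide, via 6-oxo germacranolide 18 (not isolated)
Conditions: DMP (1,1,1-triacetoxy-1,2-benziodoxol-3(1H)-one), NaHCO3, CH2Cl2, 0 °C; crude, then NaBH4, CeCl3·7H2O, MeOH, −78 °C
Reagents that add atoms: none
Why: Periodinane oxidation erases C6 and Luche reduction rebuilds it. In the crown conformer the carbonyl face that carries the C14 and C15 methyl groups is screened, so hydride should enter on the side of H7 and leave the hydroxyl cis to C11 (6S). Cerium-assisted borohydride adds 1,2 and spares the methylene lactone.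

Step 14
Reactants: 19 (1(10)E,4E,6S,7S,8R,9S)-6-hydroxy-9-(isobutyryloxy)germacra-1(10),4,11(13)-trien-12,8-olide
Product: 20 (5S,6S,7S,8R,9S,10S)-6-hydroxy-9-(isobutyryloxy)elema-1,3,11(13)-trien-12,8-olide
Conditions: 1,2-dichlorobenzene (0.01 M), BHT (cat.), 190 °C, argon, base-washed sealed tube
Reagents that add atoms: none
Why: Heating lets the two E alkenes of the cyclodeca-1,5-diene, held face to face across the ring, undergo a concerted suprafacial [3,3] shift through a chair-like six-centre transition state in which C5–C10 forms while C2–C3 breaks; the closest known reaction is the thermal germacrene-to-elemene (germacranolide-to-elemanolide) rearrangement. The cyclohexane is closed by transannular ring contraction of the ten-membered ring, so no exo or endo mode applies. C5 and C10 are set together: the E,E geometry in the chair places the C14 methyl trans to H5, that is, vinyl and isopropenyl trans. Their absolute sense follows from the trans lactone, which fixes C7 and C8 as a diequatorial pair of the forming chair; the gauche C1–C10···C5–C4 arrangement that the chair transition state needs is then available only with both alkenyl arms equatorial (5S,10S), because the other face would demand a trans-diaxial arrangement that cannot close. The step needs chair over boat selectivity, which the crossed E,E diene provides, and a favourable equilibrium, which the release of transannular strain and of the allylic strain between the C6 hydroxyl and the C15 methyl of 19 should provide. The alcohol, lactone and ester lie outside the pericyclic array (C6 is attached to a diene terminus, so no oxy-Cope path exists); BHT and base-washed glass guard the methylene lactone against radical polymerisation and the diene against acid-induced transannular cyclisation.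

Step 15
Reactants: 20 (5S,6S,7S,8R,9S,10S)-6-hydroxy-9-(isobutyryloxy)elema-1,3,11(13)-trien-12,8-olide
Product: 22 (5R,6S,7S,8R,9S,10S)-6-hydroxy-9-(isobutyryloxy)-15-oxoelema-1,3,11(13)-trien-12,8-olide, via C15 allylic alcohol 21 (not isolated)
Conditions: SeO2 (0.5 equiv), t-BuOOH, CH2Cl2, rt; crude, then MnO2, CH2Cl2, rt
Reagents that add atoms: selenium dioxide, O=[Se]=O; tert-butyl hydroperoxide, CC(C)(C)OO
Why: The isopropenyl group is the only electron-rich alkene with allylic hydrogens (the vinyl group has none, the methylene lactone is electron-poor); the methyl group should react in the ene step because H5 lies near the nodal plane of the alkene in the hindered rotamer. MnO2 then oxidises only the primary allylic alcohol and leaves the C6 alcohol.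

Step 16
Reactants: 22 (5R,6S,7S,8R,9S,10S)-6-hydroxy-9-(isobutyryloxy)-15-oxoelema-1,3,11(13)-trien-12,8-olide
Product: 23 (1RS,5R,6S,7S,8R,9S,10R)-1,2-epoxy-6-hydroxy-9-(isobutyryloxy)-15-oxoelema-3,11(13)-dien-12,8-olide (both C1 epimers)
Conditions: dimethyldioxirane (acetone solution), 0 °C to rt
Reagents that add atoms: dimethyldioxirane, CC1(C)OO1
Why: Electrophilic epoxidation under neutral conditions: the vinyl group is the only alkene not conjugated to a carbonyl, and the enal and methylene lactone react much more slowly; no face preference is assumed for a vinyl group on a quaternary carbon.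

Step 17
Reactants: 23 (1RS,5R,6S,7S,8R,9S,10R)-1,2-epoxy-6-hydroxy-9-(isobutyryloxy)-15-oxoelema-3,11(13)-dien-12,8-olide (both C1 epimers)
Product: 24 (1R,5R,6S,7S,8R,9S,10R)-1,2-epoxy-6-hydroxy-9-(isobutyryloxy)-15-oxoelema-3,11(13)-dien-12,8-olide
Conditions: (R,R)-[N,N'-bis(3,5-di-tert-butylsalicylidene)cyclohexane-1,2-diaminato]cobalt acetate (trivalent cobalt, 5 mol %), H2O (0.6 equiv), THF, 0 °C to rt
Reagents that add atoms: none
Why: Hydrolytic kinetic resolution: the cobalt–salen complex opens terminal epoxides with water at the CH2 terminus under strong catalyst control, so it should hydrolyse the (1S)-epimer to a polar diol and leave the (1R)-epoxide, which is the target.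

## Compound list

1 | geraniol | CC(C)=CCC/C(C)=C/CO | starting material
2 | tert-butyl{[(2E)-3,7-dimethylocta-2,6-dien-1-yl]oxy}dimethylsilane | CC(C)=CCC/C(C)=C/CO[Si](C)(C)C(C)(C)C | intermediate
3 | (2E,6E)-8-[(tert-butyldimethylsilyl)oxy]-2,6-dimethylocta-2,6-dien-1-ol | OC/C(C)=C/CC/C(C)=C/CO[Si](C)(C)C(C)(C)C | intermediate
4 | (2E,6E)-8-[(tert-butyldimethylsilyl)oxy]-2,6-dimethylocta-2,6-dienal | O=C/C(C)=C/CC/C(C)=C/CO[Si](C)(C)C(C)(C)C | intermediate
5 | but-2-yne-1,4-diol | OCC#CCO | starting material
6 | cyclic lithium alkenylalanate from anti hydroalumination (drawn in simplified monomeric form) | [Li+].[Li+].[O-]CC1=CCO[AlH2-]1 | intermediate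
7 | (Z)-2-iodobut-2-ene-1,4-diol | OC/C(I)=C/CO | intermediate
8 | 3-(hydroxymethyl)furan-2(5H)-one | O=C1OCC=C1CO | intermediate
9 | triethyl({2-[(triethylsilyl)oxy]furan-3-yl}methoxy)silane | CC[Si](CC)(CC)OCc1ccoc1O[Si](CC)(CC)CC | intermediate
10 | (5R)-5-[(1S,2E,6E)-8-[(tert-butyldimethylsilyl)oxy]-1-hydroxy-2,6-dimethylocta-2,6-dien-1-yl]-3-{[(triethylsilyl)oxy]methyl}furan-2(5H)-one | O=C1O[C@@H]([C@@H](O)/C(C)=C/CC/C(C)=C/CO[Si](C)(C)C(C)(C)C)C=C1CO[Si](CC)(CC)CC | intermediate
11 | isobutyryl chloride | CC(C)C(Cl)=O | starting material
12 | (1S,2E,6E)-8-[(tert-butyldimethylsilyl)oxy]-2,6-dimethyl-1-[(2R)-5-oxo-4-{[(triethylsilyl)oxy]methyl}-2,5-dihydrofuran-2-yl]octa-2,6-dien-1-yl 2-methylpropanoate | O=C1O[C@@H]([C@@H](OC(=O)C(C)C)/C(C)=C/CC/C(C)=C/CO[Si](C)(C)C(C)(C)C)C=C1CO[Si](CC)(CC)CC | intermediate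
13 | (1S,2E,6E)-8-[(tert-butyldimethylsilyl)oxy]-1-[(2R)-4-(hydroxymethyl)-5-oxo-2,5-dihydrofuran-2-yl]-2,6-dimethylocta-2,6-dien-1-yl 2-methylpropanoate | O=C1O[C@@H]([C@@H](OC(=O)C(C)C)/C(C)=C/CC/C(C)=C/CO[Si](C)(C)C(C)(C)C)C=C1CO | intermediate
14 | (1S,2E,6E)-1-[(2R)-4-(bromomethyl)-5-oxo-2,5-dihydrofuran-2-yl]-8-[(tert-butyldimethylsilyl)oxy]-2,6-dimethylocta-2,6-dien-1-yl 2-methylpropanoate | O=C1O[C@@H]([C@@H](OC(=O)C(C)C)/C(C)=C/CC/C(C)=C/CO[Si](C)(C)C(C)(C)C)C=C1CBr | intermediate
15 | (1S,2E,6E)-1-[(2R)-4-(bromomethyl)-5-oxo-2,5-dihydrofuran-2-yl]-8-hydroxy-2,6-dimethylocta-2,6-dien-1-yl 2-methylpropanoate | O=C1O[C@@H]([C@@H](OC(=O)C(C)C)/C(C)=C/CC/C(C)=C/CO)C=C1CBr | intermediate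
16 | (1S,2E,6E)-1-[(2R)-4-(bromomethyl)-5-oxo-2,5-dihydrofuran-2-yl]-2,6-dimethyl-8-oxoocta-2,6-dien-1-yl 2-methylpropanoate | O=C1O[C@@H]([C@@H](OC(=O)C(C)C)/C(C)=C/CC/C(C)=C/C=O)C=C1CBr | intermediate
17 | (1(10)E,4E,6R,7S,8R,9S)-6-hydroxy-9-(isobutyryloxy)germacra-1(10),4,11(13)-trien-12,8-olide | C=C1C(=O)O[C@@H]2[C@@H]1[C@H](O)/C=C(C)/CC/C=C(C)/[C@@H]2OC(=O)C(C)C | intermediate
18 | (1(10)E,4E,7R,8R,9S)-9-(isobutyryloxy)-6-oxogermacra-1(10),4,11(13)-trien-12,8-olide | C=C1C(=O)O[C@@H]2[C@@H]1C(=O)/C=C(C)/CC/C=C(C)/[C@@H]2OC(=O)C(C)C | intermediate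
19 | (1(10)E,4E,6S,7S,8R,9S)-6-hydroxy-9-(isobutyryloxy)germacra-1(10),4,11(13)-trien-12,8-olide | C=C1C(=O)O[C@@H]2[C@@H]1[C@@H](O)/C=C(C)/CC/C=C(C)/[C@@H]2OC(=O)C(C)C | intermediate
20 | (5S,6S,7S,8R,9S,10S)-6-hydroxy-9-(isobutyryloxy)elema-1,3,11(13)-trien-12,8-olide | C=C1C(=O)O[C@@H]2[C@@H]1[C@@H](O)[C@@H](C(C)=C)[C@](C)(C=C)[C@@H]2OC(=O)C(C)C | intermediate
21 | (5S,6S,7S,8R,9S,10S)-6,15-dihydroxy-9-(isobutyryloxy)elema-1,3,11(13)-trien-12,8-olide | C=C1C(=O)O[C@@H]2[C@@H]1[C@@H](O)[C@@H](C(=C)CO)[C@](C)(C=C)[C@@H]2OC(=O)C(C)C | intermediate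
22 | (5R,6S,7S,8R,9S,10S)-6-hydroxy-9-(isobutyryloxy)-15-oxoelema-1,3,11(13)-trien-12,8-olide | C=C1C(=O)O[C@@H]2[C@@H]1[C@@H](O)[C@@H](C(=C)C=O)[C@](C)(C=C)[C@@H]2OC(=O)C(C)C | intermediate
23 | (1RS,5R,6S,7S,8R,9S,10R)-1,2-epoxy-6-hydroxy-9-(isobutyryloxy)-15-oxoelema-3,11(13)-dien-12,8-olide (both C1 epimers) | C=C1C(=O)O[C@@H]2[C@@H]1[C@@H](O)[C@@H](C(=C)C=O)[C@](C)(C1CO1)[C@@H]2OC(=O)C(C)C | intermediate
24 | (1R,5R,6S,7S,8R,9S,10R)-1,2-epoxy-6-hydroxy-9-(isobutyryloxy)-15-oxoelema-3,11(13)-dien-12,8-olide | C=C1C(=O)O[C@@H]2[C@@H]1[C@@H](O)[C@@H](C(=C)C=O)[C@](C)([C@@H]1CO1)[C@@H]2OC(=O)C(C)C | target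

## Step count and least certain steps

Total: 17 steps. Longest linear sequence: 15 steps (5 to 24, steps 3–17); the branch from 1 contributes steps 1–2.

**Step 14 (key step).** The rearrangement may stop at an unfavourable equilibrium, or be slowed because the C6 hydroxyl, syn to the C15 methyl, destabilises the crown conformer that the chair transition state needs. A boat pathway would then leak to the cis-dialkenyl isomer. Long heating can also polymerise the methylene lactone or shift the allylic C9 ester by a 1,3-acyloxy migration. Fallback: set out from 17, whose C6 hydroxyl is free of that strain. Heating it under the conditions of step 14 should give the 6-epi-elemanolide F1. DMP with NaHCO3 oxidises F1 to the 6-oxo-elemanolide F2. NaBH4/CeCl3·7H2O at −78 °C then reduces F2; axial approach of hydride is blocked by the syn-axial C14 methyl, so the axial alcohol should form, and the route is rejoined at 20.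

**Step 12.** Intermolecular coupling may compete with ring closure, the allylmetal may be protonated, or face control at C7 may be lost so that the cis lactone forms. Fallback: set out from 16 and convert the bromide with (Bu3Sn)2 and Pd(PPh3)4 (cat.) in THF into the allylstannane F3. Close the ring with BF3·OEt2 in CH2Cl2 at −78 °C under high dilution; this is a Lewis acid-promoted addition through an open transition state and does not depend on a chromium chair. The route is rejoined at 17; either C6 epimer is acceptable because step 13 passes through 18.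

**Step 13.** Hydride addition may show poor facial selectivity if ketone 18 leaves the crown conformer, and enolisation of 18 at C7 may move the exocyclic alkene into conjugation. Fallback: set out from 17 and invert C6 without a ketone, by Mitsunobu reaction with formic acid (PPh3, DIAD, THF, 0 °C) to the inverted formate F4. Brief methanolysis (KHCO3, MeOH, 0 °C) leaves the isobutyrate and the methylene lactone intact and rejoins the route at 19.

**Step 6.** The 3-silyloxymethyl group may erode enantio- or diastereocontrol of the vinylogous aldol addition.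

**Step 16.** The dioxirane may over-oxidise the aldehyde to the acid or the C6 alcohol to the ketone before the hindered vinyl group is consumed. Fallback: set out from 22 and add HOBr across the vinyl group (NBS, THF/H2O, 0 °C) to the bromohydrin F5, formed as both C1 epimers. Ring closure with Ag2O in CH2Cl2 avoids free base and rejoins the route at 23.

## Further compounds

F1 | step 14 | (5S,6R,7S,8R,9S,10S)-6-hydroxy-9-(isobutyryloxy)elema-1,3,11(13)-trien-12,8-olide | C=C1C(=O)O[C@@H]2[C@@H]1[C@H](O)[C@@H](C(C)=C)[C@](C)(C=C)[C@@H]2OC(=O)C(C)C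
F2 | step 14 | (5S,7R,8R,9S,10S)-9-(isobutyryloxy)-6-oxoelema-1,3,11(13)-trien-12,8-olide | C=C1C(=O)O[C@@H]2[C@@H]1C(=O)[C@@H](C(C)=C)[C@](C)(C=C)[C@@H]2OC(=O)C(C)C
F3 | step 12 | (1S,2E,6E)-2,6-dimethyl-8-oxo-1-{(2R)-5-oxo-4-[(tributylstannyl)methyl]-2,5-dihydrofuran-2-yl}octa-2,6-dien-1-yl 2-methylpropanoate | O=C1O[C@@H]([C@@H](OC(=O)C(C)C)/C(C)=C/CC/C(C)=C/C=O)C=C1C[Sn](CCCC)(CCCC)CCCC
F4 | step 13 | (1(10)E,4E,6S,7S,8R,9S)-6-(formyloxy)-9-(isobutyryloxy)germacra-1(10),4,11(13)-trien-12,8-olide | C=C1C(=O)O[C@@H]2[C@@H]1[C@@H](OC=O)/C=C(C)/CC/C=C(C)/[C@@H]2OC(=O)C(C)C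
F5 | step 16 | (1RS,5R,6S,7S,8R,9S,10R)-2-bromo-1,6-dihydroxy-9-(isobutyryloxy)-15-oxoelema-3,11(13)-dien-12,8-olide (both C1 epimers) | C=C1C(=O)O[C@@H]2[C@@H]1[C@@H](O)[C@@H](C(=C)C=O)[C@](C)(C(O)CBr)[C@@H]2OC(=O)C(C)C
A1 | alternative 1 | trans-fused γ-butyrolactone, C11 methylene not yet installed (C6 silyl ether, C1/C2 acetonide) | C1C(=O)O[C@@H]2[C@@H]1[C@@H](O[Si](C)(C)C(C)(C)C)[C@@H](C(C)=C)[C@](C)([C@@H]3COC(C)(C)O3)[C@@H]2OC(=O)C(C)C
A2 | alternative 1 | O8 diazoacetate of the corresponding cyclohexanol | [N-]=[N+]=CC(=O)O[C@@H]1C[C@@H](O[Si](C)(C)C(C)(C)C)[C@@H](C(C)=C)[C@](C)([C@@H]2COC(C)(C)O2)[C@@H]1OC(=O)C(C)C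
A3 | alternative 2 | trans-8-hydroxycyclohexane with methyl acetate arm at C7 | COC(=O)C[C@H]1[C@@H](O[Si](C)(C)C(C)(C)C)[C@@H](C(C)=C)[C@](C)(C=C)[C@H](OCc2ccc(OC)cc2)[C@@H]1O
A4 | alternative 2 | open-chain C8 aldehyde with (E)-enoate at C7 | COC(=O)/C=C/[C@@H](O[Si](C)(C)C(C)(C)C)[C@@H](C(C)=C)[C@](C)(C=C)[C@H](OCc1ccc(OC)cc1)C=O
A5 | alternative 3 | C6 cyclohexanone with methyl acetate arm at C7 | O=C1C[C@](C)(C=C)[C@H](OC(=O)C(C)C)[C@H](O[Si](C)(C)C(C)(C)C)[C@H]1CC(=O)OC
A6 | alternative 3 | open-chain C6 aldehyde with (E)-enoate at C7 | O=CC[C@](C)(C=C)[C@H](OC(=O)C(C)C)[C@H](O[Si](C)(C)C(C)(C)C)/C=C/C(=O)OC
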